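## Structural features

The target is (13S)-15-acetoxylabd-7-en-17-oic acid, a normal-series labdane. It is a trans-fused decalin: ring A (C1–C5, C10) carries the gem-dimethyl group on C4, and ring B (C5–C10) carries the angular methyl C20 on C10, the carboxyl carbon C17 on the C7=C8 alkene and, on C9, the chain C11–C16 ending in a primary acetate. Three ring stereocentres stand in a row: C5 (S, 5α-H), the quaternary C10 (S, β-methyl) and C9 (R, 9α-H, chain β and cis to C20). The fourth stereocentre, C13 (S), lies four bonds from C9 and can neither direct the ring centres nor be directed by them. The fragile groups are the acetate (no hydride, organometallic or hydroxide reagents once it is in place), the trisubstituted alkene, which must end at C7–C8, and the free acid. The real difficulty is the C9–C10 bond, which joins a tertiary carbon to a quaternary one flanked through C5 by the second quaternary carbon C4, and the ring centres must be set in absolute terms by a reagent. The chain C9/C11–C16 corresponds atom for atom to (S)-citronellol after cleavage of its alkene, so C13 can be bought. The key step uses the fact that C17–C8–C9 is an enal unit and that ring B is the cyclohexene formed from this unit and the four carbons C10=C5–C6=C7 of a vinylcyclohexene built on ring A. An oxygen on C7 steers the regiochemistry and later leaves to create the C7=C8 alkene.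

## Logic of the disconnections

**14 ⇒ 13.** No skeletal bond is cut; the C17 acid is traced to the C17 aldehyde. The aldehyde is what the cycloaddition delivers and what makes C8–H acidic for the elimination. The gain is that the only acidic proton of the target is absent from all earlier steps. The forward step must oxidise C17 without touching the C7=C8 alkene, C9–H or the acetate.

**13 ⇒ 12.** The C7=C8 π bond is exchanged for a C7–O bond and C8–H. An oxygen β to the aldehyde fixes the alkene position without a regiochemical choice and is the donor that the cycloaddition needs. The gain is two sp3 centres that a [4+2] adduct carries naturally. The forward step needs the silyloxy group to leave from the enolate of 12. This is asked of the silyl ether directly, which saves the deprotection and acylation that a better leaving group would cost.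

**12 ⇒ 11.** The C5–H and C6–H bonds are removed to reveal the C5=C6 alkene that a Diels–Alder reaction leaves behind. The gain is that C5 need not be set in the ring-forming step. The forward step must put hydrogen on the α face of C5 in the presence of an aldehyde. The α face of this alkene carries the pseudoaxial C7 silyloxy group and the β face carries C20, so a method that fixes C5 at a radical stage is preferred to one that needs an open alkene face.

**11 ⇒ 6 + 8.** C7–C8 and C9–C10 are cut in a retro-[4+2]. This removes ring B, two skeletal bonds and the stereocentres C7, C8, C9 and C10 at once, and splits the molecule into two pieces of similar size. The forward step must bond C10 to C9 (regiochemistry), pass through the endo transition state (chain cis to C20), attack one face of the enal only, and overcome the low reactivity of a fully substituted diene terminus. Carrying the C15 oxygen as the acetate of the target from the start makes it a spectator and removes two late protecting-group steps.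

**8 ⇒ 7.** The O–Si bond is cut; 8 is the silyl dienol ether of a β,γ-unsaturated aldehyde whose C6 protons are doubly activated. The gain is a one-step entry from a bulk chemical. The forward step must give the E enol ether, the only isomer that can reach the s-cis diene geometry.

**6 ⇒ 4 + 5.** The C8=C9 alkene is cut as a Wittig disconnection with a stabilised formylmethylene ylide. The gain is a saturated aldehyde whose carbonyl carbon becomes C9. The forward step needs E selectivity and a single homologation.

**4 ⇒ 2 ⇒ 1.** The C9 carbonyl comes from oxidative cleavage of the trisubstituted alkene of 2, and the acetate comes from acylation of 1. The gain is that C13 is bought in the correct configuration. The forward steps only need to leave C13 untouched, which they do because it is not adjacent to any reacting centre.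

## Other disconnections considered

**Alternative 1:** C5–C10 and C8–C9 are cut, opening both rings to the achiral trienimide A1.
- **Forward step:** with [Cu(t-Bu-box)](SbF6)2, a chiral Lewis acid of divalent copper, the chelated (E)-3-methylenoyl imide (C9=C10) would add intramolecularly to the (E,E)-diene C5–C8 and give the trans-fused bicycle A2 with C5, C8, C9 and C10 set.
- **In favour:** both rings and the ring-fusion hydrogen come from one operation, which is better than the chosen plan, where C5 needs a separate reduction. Intramolecularity offsets the low reactivity of a trisubstituted dienophile. The catalyst class is established for trienimides.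
- **Against:** a β,β-disubstituted enoyl imide has a strained s-cis chelate and is outside what this catalyst has been shown to activate. A2 has its alkene at C6–C7, C17 as an ether and only C11 of the chain, so an alkene transposition, two oxidations at C17, a C11–C12 coupling and a separate introduction of C13 must follow. A1 itself needs a long stereodefined linear synthesis.
- **Comparison:** structurally A2 answers C5 better and everything around C8 and the chain worse. Mechanistically both plans stake the quaternary C10 on a cycloaddition; A1 has the entropic advantage and 6 + 8 the electronic one. In step economy the chosen plan is clearly shorter, because C17, the alkene position and the whole chain are in place when the ring closes.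

**Alternative 2:** only C8–C9 is cut; ring A with C5 and C10 already set is kept in the seco precursor A3, an α-bromoenoate with a C9=C11 alkene.
- **Forward step:** Bu3SnH with AIBN would generate the C8 vinyl radical, which closes 6-exo on C9; the C11 radical is then reduced to give A4.
- **In favour:** a radical addition is less sensitive to the neopentyl environment of C9 than a polar or pericyclic step, which is better than the chosen plan for the hindered bond. A4 already has the C7=C8 alkene conjugated with C17 at the acid oxidation level, so neither a C7 leaving group nor a C5 reduction is needed. A chair-like transition state should place the chain equatorial (9α-H).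
- **Against:** the quaternary C10 next to C5 is not solved but moved into the synthesis of A3, which needs its own enantioselective construction of a trans-1,2-disubstituted cyclohexane with a vinyl-bearing quaternary carbon. 1,6-Hydrogen transfer from the C20 or C4 methyl groups and 7-endo closure compete. Tin is used stoichiometrically. The methyl ester and silyl ether of A4 must be exchanged for acid and acetate in about three further steps.
- **Comparison:** in the endgame A4 is the equal or the better of 11. In overall structure-building the chosen plan does more per step, because it creates C9 and C10 catalytically in the ring-forming event. Total step count should favour the chosen plan unless A3 can be reached in very few steps.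

**Alternative 3:** C9–C10 and C5–C6 are cut; ring A is 2,2,6-trimethylcyclohexanone as its chiral imine A5, and C6–C9 with C17 come from the alkylidene acetoacetate A6.
- **Forward step:** the secondary enamine tautomer of A5 would add through C10 to C9 of A6. After hydrolysis the acetyl methyl (C6) condenses on the C5 ketone to give the enone A7.
- **In favour:** ring A is a cheap ketone and the amine is recoverable. The doubly activated acceptor is a stronger electrophile than an enal iminium ion and is arguably better matched to the hindered C10. The reaction class is established for quaternary centres next to a ketone. The C7 ketone and C17 ester of A7 are usefully placed.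
- **Against:** the gem-dimethyl group on the other α-carbon changes imine formation and enamine geometry relative to the known cases. Only C10 is under auxiliary control, while C9 arises in an open transition state from a geometrically mobile acceptor. The aldol closure must attack a carbonyl flanked by two quaternary carbons. After A7 the enone must be reduced to set C5, the C7 ketone reduced and eliminated, and ester and silyl ether exchanged for acid and acetate, about six further steps.
- **Comparison:** A5 + A6 is the equal of the chosen plan in convergence and better in the electrophilicity offered to C10. It is weaker in control of C9 and in the ring closure, and it is longer after the key step.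

Key step: step 5

Assumption: labdane numbering is used throughout; (2,6,6-trimethylcyclohex-1-en-1-yl)acetaldehyde (7) is taken as a purchasable flavour chemical; the (2R,5R) catalyst is assigned from the usual shielding model of benzyl imidazolidinone iminium ions.

## Steps

Step 1
Reactants: 1 (S)-citronellol
Product: 2 (S)-citronellyl acetate
Conditions: Ac2O, pyridine, DMAP (cat.), 0 °C → rt
Reagents that add atoms: acetic anhydride, CC(=O)OC(C)=O
Why: DMAP-catalysed acylation of a primary alcohol; C13 is not involved, and the acetate installed here is the one found in the target.

Step 2
Reactants: 2 (S)-citronellyl acetate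
Product: 4 (4S)-6-acetoxy-4-methylhexanal, via secondary ozonide 3 (not isolated)
Conditions: O3, CH2Cl2, −78 °C; then Me2S, −78 °C → rt
Reagents that add atoms: ozone, [O-][O+]=O
Why: Ozonolysis of the electron-rich trisubstituted alkene with reductive work-up; the ester is inert and the stereocentre is two carbons from the new aldehyde, so it cannot epimerise.

Step 3
Reactants: 4 (4S)-6-acetoxy-4-methylhexanal; 5 (triphenylphosphoranylidene)acetaldehyde
Product: 6 (S,E)-8-acetoxy-6-methyloct-2-enal
Conditions: toluene, 80 °C
Reagents that add atoms: none
Why: Wittig reaction of a stabilised ylide, which gives the E enal under thermodynamic control of oxaphosphetane formation; the product enal is less electrophilic than 4, so a slight excess of ylide should stop at one homologation.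

Step 4
Reactants: 7 (2,6,6-trimethylcyclohex-1-en-1-yl)acetaldehyde
Product: 8 tert-butyldimethyl{[(E)-2-(2,6,6-trimethylcyclohex-1-en-1-yl)vinyl]oxy}silane
Conditions: TBSOTf, Et3N, CH2Cl2, −78 → 0 °C
Reagents that add atoms: tert-butyldimethylsilyl trifluoromethanesulfonate, CC(C)(C)[Si](C)(C)OS(=O)(=O)C(F)(F)F
Why: Soft enolisation: O-silylation makes the doubly activated C6–H acidic enough for Et3N and gives the conjugated 1-silyloxy diene. The E isomer is expected to dominate because the Z isomer presses the silyloxy group against the methyl groups flanking C5; any Z isomer cannot reach the s-cis geometry and would pass through step 5 unchanged.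

Step 5
Reactants: 6 (S,E)-8-acetoxy-6-methyloct-2-enal; 8 tert-butyldimethyl{[(E)-2-(2,6,6-trimethylcyclohex-1-en-1-yl)vinyl]oxy}silane
Product: 11 (13S)-15-acetoxy-7α-(tert-butyldimethylsilyloxy)labd-5-en-17-al (8α-formyl; 9α-H; 10β-methyl), via enal iminium ion 9 (not isolated), via cycloadduct iminium ion 10 (not isolated)
Conditions: (2R,5R)-5-benzyl-2-tert-butyl-3-methylimidazolidin-4-one·CF3CO2H (20 mol%), 8 (2 equiv), CH2Cl2 (1 M), H2O (2 equiv), −20 → 4 °C
Reagents that add atoms: water, O
Why: Proposed new method: condensation of 6 with the amine salt gives the (E)-iminium ion 9, whose lowered LUMO is attacked by the electron-rich 1-silyloxy diene 8 in a concerted but strongly asynchronous [4+2] cycloaddition in which the C9–C10 bond runs ahead of C7–C8, and hydrolysis of 10 releases 11 and the catalyst. The closest known reaction types are amine-catalysed endo-selective Diels–Alder reactions of enals with 1-acyloxy dienes, the thermal cycloaddition of 1,3,3-trimethyl-2-vinylcyclohexene with acetylenic esters, and iminium-catalysed vinylogous Mukaiyama–Michael additions in which a fully substituted silyloxy-diene carbon adds to a β-alkyl enal; an amine-catalysed cycloaddition at a tetrasubstituted diene terminus with an inside methyl group has not been shown, so reactivity and not selectivity is the open point. Ring B is closed through a six-membered pericyclic transition state that joins both diene termini to the dienophile, the ring A alkene C5=C10 moving to C5=C6. Regiochemistry follows from the oxygen on C7, which puts the largest HOMO coefficient on C10, so C10 bonds to the β-carbon C9 and C7 to the α-carbon C8. C9 is set by the catalyst, whose benzyl group covers the C9 Re face of the s-trans (E)-iminium ion so that the diene adds to the C9 Si (C8 Re) face. C10 and C7 are set relative to C9 by the endo transition state, which places the C9 chain cis to the C20 methyl and, because the enol ether is E, the silyloxy group α and cis to the formyl group. C8 follows from suprafacial addition to the (E)-alkene (formyl trans to the chain) and is expendable because it becomes sp2 in step 7. The step therefore needs regio-, endo- and facial selectivity, secured by the C7 oxygen, by the iminium ion and by the benzyl shield; the excess of 8, the mild acid and the small amount of water are chosen so that the dienol ether outlives the reaction.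

Step 6
Reactants: 11 (13S)-15-acetoxy-7α-(tert-butyldimethylsilyloxy)labd-5-en-17-al
Product: 12 (13S)-15-acetoxy-7α-(tert-butyldimethylsilyloxy)labdan-17-al (5α-H)
Conditions: Mn(dpm)3 (10 mol%), PhSiH3, t-BuOOH, i-PrOH, rt, degassed
Reagents that add atoms: none
Why: Hydrogen-atom-transfer hydrogenation: a manganese hydride formed from Mn(dpm)3 and PhSiH3 transfers a hydrogen atom to the less substituted C6. The tertiary C5 radical then takes its hydrogen on the α face, anti to the axial C20 methyl, which gives the more stable trans-decalin without needing an open alkene face. Acetate and silyl ether are inert, and the hindered alkene is expected to react faster than the aldehyde.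

Step 7
Reactants: 12 (13S)-15-acetoxy-7α-(tert-butyldimethylsilyloxy)labdan-17-al
Product: 13 (13S)-15-acetoxylabd-7-en-17-al
Conditions: DBU (2 equiv), CH2Cl2, rt → 40 °C
Reagents that add atoms: none
Why: E1cB elimination: DBU deprotonates C8 next to the aldehyde, and the axial 7α-silyloxy group, anti-periplanar to the axial 8β-H, leaves as silanolate to give the conjugated enal. The leaving group sits only on C7, so no regiochemical choice arises; C9–H is not acidified and the primary acetate is stable to the amidine base.

Step 8
Reactants: 13 (13S)-15-acetoxylabd-7-en-17-al
Product: 14 (13S)-15-acetoxylabd-7-en-17-oic acid (CNP0412535.1)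
Conditions: NaClO2, NaH2PO4, 2-methylbut-2-ene, t-BuOH/H2O, 0 °C → rt
Reagents that add atoms: sodium chlorite, [Na+].[O-]Cl=O
Why: Pinnick oxidation: chlorous acid converts the enal into the conjugated acid at about pH 4 while the scavenger removes hypochlorous acid, so the alkene, C9 and the acetate are untouched.

## Compound list

1 | (S)-citronellol, (3S)-3,7-dimethyloct-6-en-1-ol | OCC[C@@H](C)CCC=C(C)C | starting material
2 | (S)-citronellyl acetate, (3S)-3,7-dimethyloct-6-en-1-yl acetate | CC(=O)OCC[C@@H](C)CCC=C(C)C | intermediate
3 | secondary ozonide, (3S)-5-(5,5-dimethyl-1,2,4-trioxolan-3-yl)-3-methylpentyl acetate (both epimers at the trioxolane carbon) | CC(=O)OCC[C@@H](C)CCC1OOC(C)(C)O1 | intermediate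
4 | (4S)-6-acetoxy-4-methylhexanal | CC(=O)OCC[C@@H](C)CCC=O | intermediate
5 | (triphenylphosphoranylidene)acetaldehyde | O=CC=P(c1ccccc1)(c1ccccc1)c1ccccc1 | starting material
6 | (S,E)-8-acetoxy-6-methyloct-2-enal | CC(=O)OCC[C@@H](C)CC/C=C/C=O | intermediate
7 | (2,6,6-trimethylcyclohex-1-en-1-yl)acetaldehyde (β-homocyclocitral) | CC1=C(CC=O)C(C)(C)CCC1 | starting material
8 | tert-butyldimethyl{[(E)-2-(2,6,6-trimethylcyclohex-1-en-1-yl)vinyl]oxy}silane | CC1=C(/C=C/O[Si](C)(C)C(C)(C)C)C(C)(C)CCC1 | intermediate
9 | (E)-iminium trifluoroacetate of 6 with (2R,5R)-5-benzyl-2-tert-butyl-3-methylimidazolidin-4-one | CC(=O)OCC[C@@H](C)CC/C=C/C=[N+]1[C@@H](C(C)(C)C)N(C)C(=O)[C@H]1Cc2ccccc2.[O-]C(=O)C(F)(F)F | intermediate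
10 | iminium trifluoroacetate of cycloadduct 11 with the same imidazolidinone (C17=N+) | CC(=O)OCC[C@@H](C)CC[C@H]1[C@H](C=[N+]3[C@@H](C(C)(C)C)N(C)C(=O)[C@H]3Cc4ccccc4)[C@H](O[Si](C)(C)C(C)(C)C)C=C2C(C)(C)CCC[C@]12C.[O-]C(=O)C(F)(F)F | intermediate
11 | (13S)-15-acetoxy-7α-(tert-butyldimethylsilyloxy)labd-5-en-17-al (8α-formyl, 9α-H, 10β-methyl) | CC(=O)OCC[C@@H](C)CC[C@H]1[C@H](C=O)[C@H](O[Si](C)(C)C(C)(C)C)C=C2C(C)(C)CCC[C@]12C | intermediate
12 | (13S)-15-acetoxy-7α-(tert-butyldimethylsilyloxy)labdan-17-al (5α-H, 8α-formyl) | CC(=O)OCC[C@@H](C)CC[C@H]1[C@H](C=O)[C@H](O[Si](C)(C)C(C)(C)C)C[C@H]2C(C)(C)CCC[C@]12C | intermediate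
13 | (13S)-15-acetoxylabd-7-en-17-al | CC(=O)OCC[C@@H](C)CC[C@H]1C(C=O)=CC[C@H]2C(C)(C)CCC[C@]12C | intermediate
14 | (13S)-15-acetoxylabd-7-en-17-oic acid (5S,9R,10S,13S) | CC(=O)OCC[C@@H](C)CC[C@H]1C(C(=O)O)=CC[C@H]2C(C)(C)CCC[C@]12C | target

## Step count and least certain steps

Total: 8 steps. Longest linear sequence: 7 steps (1 → 2 → 4 → 6 → 11 → 12 → 13 → 14, steps 1, 2, 3, 5, 6, 7, 8); the diene arm is one step.

**Step 5 (key step).** The most likely failure is that the cycloaddition is too slow: bond formation to the fully substituted C10 with its inside methyl group may not compete with protodesilylation of 8 by the acid salt and water, or with Mukaiyama–Michael attack through the unhindered C6. The fallback leaves covalent aminocatalysis for chiral Lewis acid catalysis, an established way of running enantioselective Diels–Alder reactions of α,β-unsaturated aldehydes with silyloxy dienes, though not yet on a diene terminus this hindered. It sets out from 6 and 8. The free enal is bound through its formyl group to a cationic oxazaborolidine: the B-(o-tolyl) oxazaborolidine of α,α-diphenylprolinol protonated by HNTf2, in the enantiomeric series that leaves the C9 Si face open. The reaction is run in dry CH2Cl2 at −78 to −40 °C. Water and amine are absent, so hydrolysis of 8 and dienamine formation from 7 cannot occur, and the stronger activation should help the bond to C10. The same endo adduct is expected, the route is rejoined at 11, and no new compound is made (F0).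

**Step 4.** The enolisation may show poor E/Z control, because the kinetic preference of amine/silyl triflate enolisation of aldehydes is weak, and the silyl group may be lost by hydrolysis on purification. The fallback fixes the geometry on a robust derivative and transfers it. Setting out from 7, Ac2O with KOAc at reflux should give the dienyl acetate, whose E isomer, (E)-2-(2,6,6-trimethylcyclohex-1-en-1-yl)vinyl acetate F1, is stable to chromatography and separable from the Z isomer. Two equivalents of MeLi in THF (−78 → 0 °C) cleave the enol acetate to lithium (E)-2-(2,6,6-trimethylcyclohex-1-en-1-yl)ethenolate F2 with retention of the double-bond geometry. TBSCl with DMPU silylates F2 on oxygen and returns to 8.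

**Step 6.** The formyl group may be reduced by the manganese hydride and silane alongside the alkene, or hydrogen may be delivered to C5 from the β face. The fallback removes the electrophilic carbonyl before the radical step. Setting out from 11, NaBH4 in MeOH at 0 °C reduces only the aldehyde and gives (13S)-15-acetoxy-7α-(tert-butyldimethylsilyloxy)labd-5-en-17-ol F3. The same hydrogen-atom-transfer hydrogenation then gives (13S)-15-acetoxy-7α-(tert-butyldimethylsilyloxy)labdan-17-ol F4. Dess–Martin periodinane buffered with NaHCO3 returns to 12.

**Step 7.** Silanolate may depart too slowly, so that the enolate of 12 is consumed by aldol self-condensation instead of elimination. The fallback replaces the leaving group. Setting out from 12, HF·pyridine in MeCN, an acidic medium in which retro-aldol opening of ring B is not expected, removes the silyl group and gives (13S)-15-acetoxy-7α-hydroxylabdan-17-al F5. MsCl with Et3N at 0 °C forms (13S)-15-acetoxy-7α-(methanesulfonyloxy)labdan-17-al F6 (not isolated), which loses methanesulfonate in the same flask by E1cB elimination and returns to 13.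

## Further compounds

F0 | step 5 | none | none
F1 | step 4 | (E)-2-(2,6,6-trimethylcyclohex-1-en-1-yl)vinyl acetate | CC(=O)O/C=C/C1=C(C)CCCC1(C)C
F2 | step 4 | lithium (E)-2-(2,6,6-trimethylcyclohex-1-en-1-yl)ethenolate | [Li+].[O-]/C=C/C1=C(C)CCCC1(C)C
F3 | step 6 | (13S)-15-acetoxy-7α-(tert-butyldimethylsilyloxy)labd-5-en-17-ol | CC(=O)OCC[C@@H](C)CC[C@H]1[C@H](CO)[C@H](O[Si](C)(C)C(C)(C)C)C=C2C(C)(C)CCC[C@]12C
F4 | step 6 | (13S)-15-acetoxy-7α-(tert-butyldimethylsilyloxy)labdan-17-ol | CC(=O)OCC[C@@H](C)CC[C@H]1[C@H](CO)[C@H](O[Si](C)(C)C(C)(C)C)C[C@H]2C(C)(C)CCC[C@]12C
F5 | step 7 | (13S)-15-acetoxy-7α-hydroxylabdan-17-al | CC(=O)OCC[C@@H](C)CC[C@H]1[C@H](C=O)[C@H](O)C[C@H]2C(C)(C)CCC[C@]12C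
F6 | step 7 | (13S)-15-acetoxy-7α-(methanesulfonyloxy)labdan-17-al | CC(=O)OCC[C@@H](C)CC[C@H]1[C@H](C=O)[C@H](OS(C)(=O)=O)C[C@H]2C(C)(C)CCC[C@]12C
A1 | alternative 1 | 3-[(2E,8E,10E)-12-(4-methoxybenzyloxy)-3,7,7-trimethyldodeca-2,8,10-trienoyl]oxazolidin-2-one | O=C1OCCN1C(=O)/C=C(\C)CCCC(C)(C)/C=C/C=C/COCc2ccc(OC)cc2
A2 | alternative 1 | N-acyloxazolidinone of 17-(4-methoxybenzyloxy)-12,13,14,15,16-pentanorlabd-6-en-11-oic acid (5α-H, 8β-CH2OPMB, 9α-H, 10β-methyl) | O=C1OCCN1C(=O)[C@H]2[C@@H](COCc4ccc(OC)cc4)C=C[C@H]3C(C)(C)CCC[C@]23C
A3 | alternative 2 | methyl (7Z,9(11)E,13S)-8-bromo-15-(tert-butyldimethylsilyloxy)-8,9-secolabda-7,9(11)-dien-17-oate (5α-H, 10β-methyl) | COC(=O)/C(Br)=C/C[C@H]1C(C)(C)CCC[C@]1(C)/C=C/C[C@H](C)CCO[Si](C)(C)C(C)(C)C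
A4 | alternative 2 | methyl (13S)-15-(tert-butyldimethylsilyloxy)labd-7-en-17-oate | CC(C)(C)[Si](C)(C)OCC[C@@H](C)CC[C@H]1C(C(=O)OC)=CC[C@H]2C(C)(C)CCC[C@]12C
A5 | alternative 3 | (S)-1-phenyl-N-(2,2,6-trimethylcyclohexylidene)ethanamine | C[C@H](N=C1C(C)CCCC1(C)C)c2ccccc2
A6 | alternative 3 | methyl (S)-2-acetyl-8-(tert-butyldimethylsilyloxy)-6-methyloct-2-enoate (E/Z mixture) | CC(=O)C(C(=O)OC)=CCC[C@H](C)CCO[Si](C)(C)C(C)(C)C
A7 | alternative 3 | methyl (13S)-15-(tert-butyldimethylsilyloxy)-7-oxolabd-5-en-17-oate (8α-CO2Me, 9α-H, 10β-methyl) | CC(C)(C)[Si](C)(C)OCC[C@@H](C)CC[C@H]1[C@H](C(=O)OC)C(=O)C=C2C(C)(C)CCC[C@]12C
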